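**Retrosynthetic overview**

- The route rests on one feature: the chain C2–C14 between carbinol C1 (on ring B, the 4-aryloxy-3,5-dihydroxyphenyl ring) and ring A (the monohydroxy ring) is thirteen unfunctionalised CH2 groups. C6–C9 can therefore be carried as a conjugated diyne and the 22-membered ring opened at its central C7–C8 bond.
- The macrocyclic 6,8-diyne comes from an acyclic bis(terminal alkyne) by Eglinton coupling. This is the only ring formed; rings A and B are bought as phenols.
- The ring A–C14 bond comes from Negishi coupling of an aryl bromide with a silylated heptynylzinc reagent. C1 comes from an aryl aldehyde and a silylated hexynyl Grignard reagent, followed by oxidation and CBS reduction to the (R)-carbinol.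
- The diaryl ether comes from Chan–Lam coupling of 3,5-bis(benzyloxy)-4-hydroxybenzaldehyde with an arylboronic acid made from 3,5-dibromophenol. It is formed before C1 exists, so that no 4-hydroxybenzylic stereocentre ever meets base.
- End game: hydrogenation (diyne to alkane, benzyl ethers to phenols), then desilylation at C1.

Key step: step 16

Remark: C1 is the carbinol carbon on ring B and C14 the benzylic CH2 on ring A. The stereocentre in the target SMILES is read as (R).

**Route**

Step 1
Reactants: 1 3,4,5-trihydroxybenzaldehyde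
Product: 2 4-(allyloxy)-3,5-dihydroxybenzaldehyde
Conditions: allyl bromide (1.05 equiv), NaHCO3 (1.5 equiv), NaI (cat.), DMF, 40 °C
Reagents that add atoms: allyl bromide, C=CCBr
Why: Chemoselective Williamson etherification, in which hydrogencarbonate ionises only the 4-OH (the most acidic, its phenoxide being conjugated with the para formyl group), so one equivalent of allyl bromide should alkylate O4 alone.

Step 2
Reactants: 2 4-(allyloxy)-3,5-dihydroxybenzaldehyde
Product: 3 4-(allyloxy)-3,5-bis(benzyloxy)benzaldehyde
Conditions: BnBr (2.4 equiv), K2CO3 (3 equiv), DMF, 60 °C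
Reagents that add atoms: benzyl bromide, BrCc1ccccc1
Why: Williamson etherification of the two remaining equivalent phenols; the allyl ether and the aldehyde are inert to carbonate and benzyl bromide.

Step 3
Reactants: 3 4-(allyloxy)-3,5-bis(benzyloxy)benzaldehyde
Product: 4 3,5-bis(benzyloxy)-4-hydroxybenzaldehyde
Conditions: Pd(PPh3)4 (5 mol%), morpholine (5 equiv), THF, rt; dilute aq. HCl work-up
Reagents that add atoms: none
Why: Tsuji–Trost deallylation, in which zerovalent palladium ionises the allyl aryl ether (the 4-formylphenoxide is a good leaving group) and morpholine traps the π-allyl unit, leaving benzyl ethers and aldehyde untouched.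

Step 4
Reactants: 5 3,5-dibromophenol
Product: 6 1-(benzyloxy)-3,5-dibromobenzene
Conditions: BnBr (1.1 equiv), K2CO3 (2 equiv), acetone, reflux
Reagents that add atoms: benzyl bromide, BrCc1ccccc1
Why: Williamson etherification of a simple phenol.

Step 5
Reactants: 6 1-(benzyloxy)-3,5-dibromobenzene
Product: 9 [3-(benzyloxy)-5-bromophenyl]boronic acid, via [3-(benzyloxy)-5-bromophenyl]lithium 7 (not isolated), via lithium aryl(triisopropoxy)borate 8 (not isolated)
Conditions: n-BuLi (1.0 equiv), Et2O, −78 °C; B(OiPr)3, −78 °C to rt; 1 M HCl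
Reagents that add atoms: triisopropyl borate, CC(C)OB(OC(C)C)OC(C)C; water, O
Why: Mono bromine–lithium exchange with one equivalent of n-BuLi at −78 °C, borylation of the aryllithium and acidic hydrolysis of the borate; the second bromide stays because the monolithiated arene is not exchanged again at this temperature.

Step 6
Reactants: 4 3,5-bis(benzyloxy)-4-hydroxybenzaldehyde; 9 [3-(benzyloxy)-5-bromophenyl]boronic acid (2.5 equiv)
Product: 10 3,5-bis(benzyloxy)-4-[3-(benzyloxy)-5-bromophenoxy]benzaldehyde
Conditions: Cu(OAc)2 (1.5 equiv), pyridine (5 equiv), powdered 4 Å MS, CH2Cl2, dry air as terminal oxidant, rt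
Reagents that add atoms: none
Why: Chan–Lam–Evans coupling, in which divalent copper acetate mediates oxidative C–O coupling of the arylboronic acid with the hindered but acidic 2,6-dialkoxyphenol at room temperature, sparing the aldehyde and the aryl bromide; the ether is made before C1 exists, so no para-hydroxybenzylic centre that could racemise through a quinone methide is ever exposed to base.

Step 7
Reactants: 11 6-chlorohex-1-yne
Product: 13 (6-chlorohex-1-yn-1-yl)trimethylsilane, via (6-chlorohex-1-yn-1-yl)lithium 12 (not isolated)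
Conditions: n-BuLi (1.05 equiv), THF, −78 °C; Me3SiCl, −78 °C to rt
Reagents that add atoms: chlorotrimethylsilane, C[Si](C)(C)Cl
Why: Deprotonation of the terminal alkyne and C-silylation of the acetylide; the primary chloride does not react with n-BuLi at −78 °C.

Step 8
Reactants: 10 3,5-bis(benzyloxy)-4-[3-(benzyloxy)-5-bromophenoxy]benzaldehyde; 13 (6-chlorohex-1-yn-1-yl)trimethylsilane
Product: 15 rac-1-{3,5-bis(benzyloxy)-4-[3-(benzyloxy)-5-bromophenoxy]phenyl}-7-(trimethylsilyl)hept-6-yn-1-ol, via [6-(trimethylsilyl)hex-5-yn-1-yl]magnesium chloride 14 (not isolated)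
Conditions: 13, Mg turnings (I2 cat.), THF, reflux; then 10, THF, −40 to 0 °C; sat. aq. NH4Cl
Reagents that add atoms: none
Why: Grignard addition, in which the primary chloride inserts magnesium in refluxing THF and the reagent adds to the aryl aldehyde at low temperature far faster than it exchanges with the aryl bromide; the carbinol is racemic here and its configuration is set in step 10.

Step 9
Reactants: 15 the racemic carbinol
Product: 16 1-{3,5-bis(benzyloxy)-4-[3-(benzyloxy)-5-bromophenoxy]phenyl}-7-(trimethylsilyl)hept-6-yn-1-one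
Conditions: Dess–Martin periodinane (1.3 equiv), CH2Cl2, rt
Reagents that add atoms: none
Why: Dess–Martin oxidation of a secondary benzylic alcohol to the aryl ketone under near-neutral conditions that leave silylalkyne, benzyl ethers and aryl bromide intact.

Step 10
Reactants: 16 the aryl ketone
Product: 17 (R)-1-{3,5-bis(benzyloxy)-4-[3-(benzyloxy)-5-bromophenoxy]phenyl}-7-(trimethylsilyl)hept-6-yn-1-ol
Conditions: (S)-2-methyl-CBS-oxazaborolidine (0.2 equiv), BH3·SMe2 (0.8 equiv), THF, −20 °C; MeOH quench
Reagents that add atoms: none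
Why: Corey–Bakshi–Shibata reduction, in which the (S)-oxazaborolidine binds the ketone with the large aryl group away from the catalyst and delivers hydride to the face that gives the (R)-carbinol (the established sense for aryl n-alkyl ketones), and catalysed ketone reduction is much faster than hydroboration of the silylalkyne at −20 °C.

Step 11
Reactants: 17 the (R)-carbinol
Product: 18 the tert-butyldimethylsilyl ether of 17, (R)-configured aryl bromide
Conditions: t-BuMe2SiCl (1.5 equiv), imidazole (3 equiv), DMF, rt
Reagents that add atoms: tert-butyldimethylsilyl chloride, CC(C)(C)[Si](C)(C)Cl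
Why: Standard imidazole-promoted O-silylation of a secondary alcohol; no bond to C1 is broken, so the configuration is kept.

Step 12
Reactants: 19 hept-6-yn-1-ol
Product: 22 7-(trimethylsilyl)hept-6-yn-1-ol, via dilithium alkoxide acetylide 20 (not isolated), via O,C-bis(trimethylsilyl) compound 21 (not isolated)
Conditions: n-BuLi (2.2 equiv), THF, −78 to 0 °C; Me3SiCl (2.4 equiv); then 1 M HCl, rt
Reagents that add atoms: chlorotrimethylsilane, C[Si](C)(C)Cl
Why: Double deprotonation and double silylation, then selective acidic hydrolysis of the labile O–SiMe3 bond, which leaves the C-silylated alkynol.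

Step 13
Reactants: 22 7-(trimethylsilyl)hept-6-yn-1-ol
Product: 23 (7-iodohept-1-yn-1-yl)trimethylsilane
Conditions: I2 (1.2 equiv), PPh3 (1.2 equiv), imidazole (1.5 equiv), CH2Cl2, 0 °C to rt
Reagents that add atoms: iodine, II
Why: Appel-type iodination, an SN2 displacement of the oxyphosphonium group by iodide at a primary carbon.

Step 14
Reactants: 18 the (R)-silyl ether aryl bromide; 23 (7-iodohept-1-yn-1-yl)trimethylsilane
Product: 25 (R)-bis(trimethylsilylalkyne), 18 with the ring A bromine replaced by a 7-(trimethylsilyl)hept-6-yn-1-yl chain, via [7-(trimethylsilyl)hept-6-yn-1-yl]zinc iodide 24 (not isolated)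
Conditions: 23, Zn dust (activated with BrCH2CH2Br and Me3SiCl), LiCl, THF, 50 °C; then 18, Pd(OAc)2 (3 mol%), SPhos (6 mol%), THF, rt to 50 °C
Reagents that add atoms: none
Why: Negishi coupling, with LiCl-assisted zinc insertion into the primary iodide followed by palladium/SPhos-catalysed sp2–sp3 coupling at the unhindered aryl bromide; the alkylzinc tolerates the silyl ether, the benzyl ethers and both silylalkynes.

Step 15
Reactants: 25 the bis(trimethylsilylalkyne)
Product: 26 (R)-bis(terminal alkyne): diaryl ether with a hept-6-ynyl arm on ring A, a 1-(tert-butyldimethylsilyloxy)hept-6-ynyl arm on ring B and three benzyl ethers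
Conditions: K2CO3 (0.5 equiv), MeOH/THF 1:1, rt
Reagents that add atoms: none
Why: Methanolysis of the two alkynyl C–SiMe3 bonds; the secondary tert-butyldimethylsilyl ether and the benzyl ethers are stable to K2CO3 in methanol.

Step 16
Reactants: 26 the (R)-bis(terminal alkyne)
Product: 27 macrocyclic 6,8-diyne, 22-membered ring, (R)-silyloxy C1, three benzyl ethers
Conditions: Cu(OAc)2 (10 equiv), pyridine, 60 °C, argon; 26 in pyridine added by syringe pump over 12 h (final concentration about 1 mM)
Reagents that add atoms: none
Why: Eglinton oxidative coupling: pyridine and copper turn each terminal alkyne into a copper acetylide, and two acetylide ligands on a dinuclear copper core are joined carbon to carbon while two divalent copper centres are reduced to monovalent copper, which forms the C7–C8 bond between two carbons of like (nucleophilic) polarity. The closest known reaction type is the Glaser–Eglinton macrocyclisation of α,ω-diynes to cyclic 1,3-diynes at high dilution. The 22-membered ring closes end to end, and the new bond is the centre of a linear C5–C10 rod, so the closure places no small-ring angle demand on the chain. No stereocentre is formed, and C1 (R) is a silyl ether inert to Cu(OAc)2 in pyridine. The one selectivity needed is ring closure over intermolecular coupling, secured by slow addition into a large excess of Cu(OAc)2 so that the concentration of uncoupled diyne stays very low; both alkynes are unhindered alkylacetylenes, so they couple at similar rates.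

Step 17
Reactants: 27 the macrocyclic 6,8-diyne
Product: 28 (R)-C1-O-tert-butyldimethylsilyl gravicycle, saturated macrocycle with three free phenols
Conditions: H2 (1 atm), 10% Pd/C, EtOAc, rt
Reagents that add atoms: none
Why: Heterogeneous hydrogenation saturates the diyne to the C6–C9 tetramethylene unit and hydrogenolyses the three aryl benzyl ethers, while the bulky silyl ether makes the benzylic C1–O bond a poor substrate for hydrogenolysis in neutral ethyl acetate.

Step 18
Reactants: 28 the C1 silyl ether
Product: 29 gravicycle, (R)-configured at C1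
Conditions: HF·pyridine, pyridine, THF, 0 °C to rt
Reagents that add atoms: none
Why: Fluoride cleavage of the Si–O bond under buffered conditions that neither ionise the benzylic C1–O bond nor generate phenoxides, so the (R) configuration is retained.

**Compound list**

1 | 3,4,5-trihydroxybenzaldehyde | O=Cc1cc(O)c(O)c(O)c1 | starting material
2 | 4-(allyloxy)-3,5-dihydroxybenzaldehyde | O=Cc1cc(O)c(OCC=C)c(O)c1 | intermediate
3 | 4-(allyloxy)-3,5-bis(benzyloxy)benzaldehyde | O=Cc1cc(OCc2ccccc2)c(OCC=C)c(OCc2ccccc2)c1 | intermediate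
4 | 3,5-bis(benzyloxy)-4-hydroxybenzaldehyde | O=Cc1cc(OCc2ccccc2)c(O)c(OCc2ccccc2)c1 | intermediate
5 | 3,5-dibromophenol | Oc1cc(Br)cc(Br)c1 | starting material
6 | 1-(benzyloxy)-3,5-dibromobenzene | Brc1cc(Br)cc(OCc2ccccc2)c1 | intermediate
7 | [3-(benzyloxy)-5-bromophenyl]lithium | [Li]c1cc(Br)cc(OCc2ccccc2)c1 | intermediate
8 | lithium [3-(benzyloxy)-5-bromophenyl]tri(isopropoxy)borate | [Li+].CC(C)O[B-](OC(C)C)(OC(C)C)c1cc(Br)cc(OCc2ccccc2)c1 | intermediate
9 | [3-(benzyloxy)-5-bromophenyl]boronic acid | OB(O)c1cc(Br)cc(OCc2ccccc2)c1 | intermediate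
10 | 3,5-bis(benzyloxy)-4-[3-(benzyloxy)-5-bromophenoxy]benzaldehyde | O=Cc1cc(OCc2ccccc2)c(Oc2cc(Br)cc(OCc3ccccc3)c2)c(OCc2ccccc2)c1 | intermediate
11 | 6-chlorohex-1-yne | ClCCCCC#C | starting material
12 | (6-chlorohex-1-yn-1-yl)lithium | [Li]C#CCCCCCl | intermediate
13 | (6-chlorohex-1-yn-1-yl)trimethylsilane | C[Si](C)(C)C#CCCCCCl | intermediate
14 | [6-(trimethylsilyl)hex-5-yn-1-yl]magnesium chloride | C[Si](C)(C)C#CCCCC[Mg]Cl | intermediate
15 | rac-1-{3,5-bis(benzyloxy)-4-[3-(benzyloxy)-5-bromophenoxy]phenyl}-7-(trimethylsilyl)hept-6-yn-1-ol | OC(CCCCC#C[Si](C)(C)C)c1cc(OCc2ccccc2)c(Oc2cc(Br)cc(OCc3ccccc3)c2)c(OCc2ccccc2)c1 | intermediate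
16 | 1-{3,5-bis(benzyloxy)-4-[3-(benzyloxy)-5-bromophenoxy]phenyl}-7-(trimethylsilyl)hept-6-yn-1-one | O=C(CCCCC#C[Si](C)(C)C)c1cc(OCc2ccccc2)c(Oc2cc(Br)cc(OCc3ccccc3)c2)c(OCc2ccccc2)c1 | intermediate
17 | (R)-1-{3,5-bis(benzyloxy)-4-[3-(benzyloxy)-5-bromophenoxy]phenyl}-7-(trimethylsilyl)hept-6-yn-1-ol | Brc1cc(OCc2ccccc2)cc(c1)Oc1c(OCc2ccccc2)cc(cc1OCc1ccccc1)[C@H](O)CCCCC#C[Si](C)(C)C | intermediate
18 | tert-butyldimethylsilyl ether of 17, (R) | Brc1cc(OCc2ccccc2)cc(c1)Oc1c(OCc2ccccc2)cc(cc1OCc1ccccc1)[C@H](O[Si](C)(C)C(C)(C)C)CCCCC#C[Si](C)(C)C | intermediate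
19 | hept-6-yn-1-ol | OCCCCCC#C | starting material
20 | dilithium salt of hept-6-yn-1-ol (alkoxide and acetylide) | [Li]OCCCCCC#C[Li] | intermediate
21 | trimethyl{[7-(trimethylsilyl)hept-6-yn-1-yl]oxy}silane | C[Si](C)(C)OCCCCCC#C[Si](C)(C)C | intermediate
22 | 7-(trimethylsilyl)hept-6-yn-1-ol | OCCCCCC#C[Si](C)(C)C | intermediate
23 | (7-iodohept-1-yn-1-yl)trimethylsilane | ICCCCCC#C[Si](C)(C)C | intermediate
24 | [7-(trimethylsilyl)hept-6-yn-1-yl]zinc iodide | I[Zn]CCCCCC#C[Si](C)(C)C | intermediate
25 | (R)-bis(trimethylsilylalkyne), Negishi product | C[Si](C)(C)C#CCCCCCc1cc(OCc2ccccc2)cc(c1)Oc1c(OCc2ccccc2)cc(cc1OCc1ccccc1)[C@H](O[Si](C)(C)C(C)(C)C)CCCCC#C[Si](C)(C)C | intermediate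
26 | (R)-bis(terminal alkyne), cyclisation precursor | C#CCCCCCc1cc(OCc2ccccc2)cc(c1)Oc1c(OCc2ccccc2)cc(cc1OCc1ccccc1)[C@H](O[Si](C)(C)C(C)(C)C)CCCCC#C | intermediate
27 | macrocyclic 6,8-diyne, (R)-silyloxy C1, three benzyl ethers | C(c1ccccc1)Oc1cc2cc(c1)Oc1c(OCc3ccccc3)cc(cc1OCc1ccccc1)[C@H](O[Si](C)(C)C(C)(C)C)CCCCC#CC#CCCCCC2 | intermediate
28 | (R)-C1-O-tert-butyldimethylsilyl gravicycle | Oc1cc2cc(c1)Oc1c(O)cc(cc1O)[C@H](O[Si](C)(C)C(C)(C)C)CCCCCCCCCCCCC2 | intermediate
29 | gravicycle | Oc1cc2cc(c1)Oc1c(O)cc(cc1O)[C@H](O)CCCCCCCCCCCCC2 | target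

**Step count**

Total steps: 18. Longest linear sequence: 13 (steps 1, 2, 3, 6, 8, 9, 10, 11, 14, 15, 16, 17, 18).

**Steps most likely to fail**

1. Step 16 (Eglinton ring closure). The danger is that intermolecular acetylide coupling to linear and cyclic oligomers outruns closure of the 22-membered ring. Fallback: close the ring by reversible olefin metathesis, which lets oligomers re-equilibrate to the monomeric ring. It sets out from 18. Methanolysis of the C–SiMe3 bond (K2CO3, MeOH) should give the terminal alkyne aryl bromide F1. Lindlar semi-hydrogenation (H2, Pd/CaCO3 poisoned with Pb(OAc)2, quinoline, EtOAc) should give the hex-5-enyl aryl bromide F2. Negishi coupling (Pd(OAc)2, SPhos, THF) with non-8-enylzinc bromide F3, made from commercial 9-bromonon-1-ene with Zn dust and LiCl, should give the diene F4. Ring-closing metathesis with the second-generation Grubbs catalyst RuCl2(=CHPh)(H2IMes)(PCy3) in dilute CH2Cl2 at reflux should form the C6=C7 bond with loss of ethene and give the 22-membered cycloalkene F5, whose alkene geometry is irrelevant. Hydrogenation of F5 over Pd/C as in step 17 saturates the alkene and removes the benzyl groups, and the route is rejoined at 28.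

2. Step 6 (Chan–Lam coupling). The danger is slow C–O bond formation at the doubly ortho-flanked, weakly nucleophilic phenoxide, so that protodeboronation and oxidative hydroxylation of the boronic acid consume the coupling partner. Fallback: an Ullmann etherification that needs no boronic acid, setting out from 4 and 6. Heating 4 with an excess of 6, CuI, picolinic acid and K3PO4 in DMSO at 90 °C should give 10 directly, where the route is rejoined. The excess of symmetric dibromide suppresses double arylation, and prolonged heating is acceptable because 4 has no stereocentre and no benzylic leaving group.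

3. Step 17 (hydrogenation). The danger is hydrogenolytic loss of the benzylic C1 oxygen, either directly or after cleavage of the silyl ether on the catalyst, during the debenzylation. Fallback: carry C1 through the hydrogenation as a ketone, whose sp2 carbon cannot be hydrogenolysed directly, and reset the stereocentre last. It sets out from 27. HF·pyridine should give the macrocyclic diynyl carbinol F6, and Dess–Martin oxidation the macrocyclic diynyl aryl ketone F7. Hydrogenation (H2, Pd/C, EtOAc, stopped once the benzyl ethers are gone) should give the saturated triphenolic ketone F8. Noyori asymmetric transfer hydrogenation with RuCl(p-cymene)[(R,R)-TsDPEN] in HCO2H/Et3N, which tolerates free phenols and gives (R)-carbinols from aryl alkyl ketones, should then give 29, where the route is rejoined.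

**Further compounds**

F1 | step 16 | (R)-aryl bromide with 1-(tert-butyldimethylsilyloxy)hept-6-ynyl arm, terminal alkyne | Brc1cc(OCc2ccccc2)cc(c1)Oc1c(OCc2ccccc2)cc(cc1OCc1ccccc1)[C@H](O[Si](C)(C)C(C)(C)C)CCCCC#C
F2 | step 16 | (R)-aryl bromide with 1-(tert-butyldimethylsilyloxy)hept-6-enyl arm | Brc1cc(OCc2ccccc2)cc(c1)Oc1c(OCc2ccccc2)cc(cc1OCc1ccccc1)[C@H](O[Si](C)(C)C(C)(C)C)CCCCC=C
F3 | step 16 | non-8-enylzinc bromide | C=CCCCCCCC[Zn]Br
F4 | step 16 | (R)-diene with non-8-enyl arm on ring A and 1-(tert-butyldimethylsilyloxy)hept-6-enyl arm on ring B | C=CCCCCCCCc1cc(OCc2ccccc2)cc(c1)Oc1c(OCc2ccccc2)cc(cc1OCc1ccccc1)[C@H](O[Si](C)(C)C(C)(C)C)CCCCC=C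
F5 | step 16 | macrocyclic 6-ene, (R)-silyloxy C1, three benzyl ethers | C(c1ccccc1)Oc1cc2cc(c1)Oc1c(OCc3ccccc3)cc(cc1OCc1ccccc1)[C@H](O[Si](C)(C)C(C)(C)C)CCCCC=CCCCCCCC2
F0 | step 6 | none | none
F6 | step 17 | macrocyclic 6,8-diyne with free (R)-C1 hydroxyl, three benzyl ethers | C(c1ccccc1)Oc1cc2cc(c1)Oc1c(OCc3ccccc3)cc(cc1OCc1ccccc1)[C@H](O)CCCCC#CC#CCCCCC2
F7 | step 17 | macrocyclic 6,8-diyne C1 ketone, three benzyl ethers | C(c1ccccc1)Oc1cc2cc(c1)Oc1c(OCc3ccccc3)cc(cc1OCc1ccccc1)C(=O)CCCCC#CC#CCCCCC2
F8 | step 17 | saturated macrocyclic C1 ketone with three free phenols | Oc1cc2cc(c1)Oc1c(O)cc(cc1O)C(=O)CCCCCCCCCCCCC2
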